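**Retrosynthetic overview**
1. Target ⇐ HF desilylation ⇐ Yamaguchi esterification of the 8‑hydroxy lactone 24 with acid 31 (made from dimethyl (R)‑malate).
2. 24 ⇐ acyclic bromo‑enal 21: one chromium‑mediated intramolecular 2‑(methoxycarbonyl)allylation (C6–C7 bond) with in‑situ lactonization closes both rings and sets C6 and C7 from C8.
3. 21 ⇐ Baylis–Hillman reaction and SN2′ bromination at a C7 aldehyde; the C1–C10 bond comes from an asymmetric Ni/Cr coupling of aldehyde 8 with vinyl bromide 12 (sets C1).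
4. 8 ⇐ anti‑carbomagnesiation of 2‑butyne‑1,4‑diol (fixes the C4=C5 geometry); 12 ⇐ 2‑bromoallylation of (R)‑glyceraldehyde acetonide (sets C8).
5. Ring order: no ring exists before step 14; the ten‑membered carbocycle and the cis‑fused α‑methylene‑γ‑lactone form together in step 14.

Assumption: in step 7 the (S)‑configured sulfonamide ligand is taken to give the (1R)‑carbinol, and its enantiomer is used if the sense is the opposite (C1–C15 = germacrane numbering; TBS = tert‑butyldimethylsilyl, TBDPS = tert‑butyldiphenylsilyl, PMB = 4‑methoxybenzyl).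

**Step 1**
Reactants: 1 2‑butyne‑1,4‑diol; 2 2‑(2‑bromoethyl)‑1,3‑dioxolane
Product: 5 (2E)‑2‑[2‑(1,3‑dioxolan‑2‑yl)ethyl]but‑2‑ene‑1,4‑diol, via Grignard reagent 3 (not isolated), via vinylmagnesium alkoxide 4 (not isolated)
Conditions: Mg, THF, 25 °C (gives 3, 3.3 equiv); then 1, CuI (10 mol%), THF, 0 → 25 °C, 18 h; aq NH4Cl
Reagents that add atoms: none
Why: Copper‑catalysed, hydroxyl‑directed anti‑carbomagnesiation of the propargylic diol puts the alkyl group on the carbon next to a magnesium alkoxide and magnesium cis to that CH2O group in a five‑membered chelate, so protonation leaves the new chain cis to the distal CH2OH, which is the C3/C6‑cis geometry of the target's C4=C5 bond.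

**Step 2**
Reactants: 5 (2E)‑2‑[2‑(1,3‑dioxolan‑2‑yl)ethyl]but‑2‑ene‑1,4‑diol
Product: 6 (2E)‑4‑[(TBDPS)oxy]‑2‑[2‑(1,3‑dioxolan‑2‑yl)ethyl]but‑2‑en‑1‑ol
Conditions: TBDPSCl (1.05 equiv), imidazole, CH2Cl2, −40 → −20 °C
Reagents that add atoms: tert‑butyldiphenylsilyl chloride, CC(C)(C)[Si](Cl)(c1ccccc1)c1ccccc1
Why: Sterically controlled monosilylation, because the CH2OH on the CH= carbon (future C6) is less hindered than the one on the fully substituted alkene carbon (future C15); the minor regioisomer and bis‑ether are removed by chromatography.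

**Step 3**
Reactants: 6 (2E)‑4‑[(TBDPS)oxy]‑2‑[2‑(1,3‑dioxolan‑2‑yl)ethyl]but‑2‑en‑1‑ol
Product: 7 (2E)‑4‑[(TBDPS)oxy]‑2‑[2‑(1,3‑dioxolan‑2‑yl)ethyl]but‑2‑en‑1‑yl acetate
Conditions: Ac2O, Et3N, DMAP (cat.), CH2Cl2, 0 °C
Reagents that add atoms: acetic anhydride, CC(=O)OC(C)=O
Why: DMAP‑catalysed acylation installs the C15 acetate that is carried unchanged to the target.

**Step 4**
Reactants: 7 (2E)‑4‑[(TBDPS)oxy]‑2‑[2‑(1,3‑dioxolan‑2‑yl)ethyl]but‑2‑en‑1‑yl acetate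
Product: 8 (2E)‑4‑[(TBDPS)oxy]‑2‑(3‑oxopropyl)but‑2‑en‑1‑yl acetate
Conditions: 1 M HCl, THF, 23 °C
Reagents that add atoms: water, O
Why: Acid‑catalysed acetal hydrolysis unmasks the C1 aldehyde, while the primary allylic acetate and the acid‑stable TBDPS ether survive dilute acid at room temperature.

**Step 5**
Reactants: 9 (R)‑2,2‑dimethyl‑1,3‑dioxolane‑4‑carbaldehyde; 10 2,3‑dibromopropene
Product: 11 (1S)‑3‑bromo‑1‑[(4R)‑2,2‑dimethyl‑1,3‑dioxolan‑4‑yl]but‑3‑en‑1‑ol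
Conditions: Zn dust, THF/sat. aq NH4Cl, 0 → 23 °C
Reagents that add atoms: none
Why: Zinc‑mediated Barbier 2‑bromoallylation adds to the α‑alkoxy aldehyde in the Felkin–Anh (non‑chelation) sense to give mainly the anti adduct, whose new carbinol is the (S)‑configured C8 (expected about 4:1 or better, minor syn isomer removed by chromatography).

**Step 6**
Reactants: 11 (1S)‑3‑bromo‑1‑[(4R)‑2,2‑dimethyl‑1,3‑dioxolan‑4‑yl]but‑3‑en‑1‑ol
Product: 12 (4R)‑4‑[(1S)‑3‑bromo‑1‑(PMB‑oxy)but‑3‑en‑1‑yl]‑2,2‑dimethyl‑1,3‑dioxolane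
Conditions: NaH, PMBCl, Bu4NI (cat.), THF/DMF, 0 → 23 °C
Reagents that add atoms: 4‑methoxybenzyl chloride, COc1ccc(CCl)cc1
Why: Williamson etherification gives a C8 ether that survives acid, chromium and fluoride, is too poor a leaving group to be expelled from the later allylchromium, and can be removed oxidatively after ring closure.

**Step 7**
Reactants: 8 (2E)‑4‑[(TBDPS)oxy]‑2‑(3‑oxopropyl)but‑2‑en‑1‑yl acetate; 12 (4R)‑4‑[(1S)‑3‑bromo‑1‑(PMB‑oxy)but‑3‑en‑1‑yl]‑2,2‑dimethyl‑1,3‑dioxolane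
Product: 13 (2E)‑4‑[(TBDPS)oxy]‑2‑{(3R,6S)‑6‑[(4R)‑2,2‑dimethyl‑1,3‑dioxolan‑4‑yl]‑3‑hydroxy‑6‑(PMB‑oxy)‑4‑methylidenehexyl}but‑2‑en‑1‑yl acetate
Conditions: CrCl2 (4 equiv), (S)‑N‑[2‑(4‑isopropyl‑4,5‑dihydrooxazol‑2‑yl)‑6‑methylphenyl]methanesulfonamide (4.4 equiv), Et3N (4.4 equiv), NiCl2 (2 mol%), THF, 23 °C
Reagents that add atoms: none
Why: Nozaki–Hiyama–Kishi coupling, in which zerovalent nickel inserts into the vinyl bromide and the derived vinylchromium adds only to the aldehyde (acetate, ketal and silyl ether are inert), with the sulfonamide‑bound chromium selecting one aldehyde face to set (1R) under reagent control.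

**Step 8**
Reactants: 13 (the C1 alcohol above)
Product: 14 (2E)‑4‑[(TBDPS)oxy]‑2‑{(3R,6S)‑3‑[(TBS)oxy]‑6‑[(4R)‑2,2‑dimethyl‑1,3‑dioxolan‑4‑yl]‑6‑(PMB‑oxy)‑4‑methylidenehexyl}but‑2‑en‑1‑yl acetate
Conditions: TBSCl, imidazole, DMAP (cat.), DMF, 23 °C
Reagents that add atoms: tert‑butyldimethylsilyl chloride, CC(C)(C)[Si](C)(C)Cl
Why: Silylation protects the allylic C1 hydroxyl from the later oxidation and bromination steps and is removed only in the last step.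

**Step 9**
Reactants: 14 (the acetonide above)
Product: 16 (2E)‑4‑[(TBDPS)oxy]‑2‑{(3R,6S)‑3‑[(TBS)oxy]‑6‑(PMB‑oxy)‑4‑methylidene‑7‑oxoheptyl}but‑2‑en‑1‑yl acetate, via vicinal diol 15 (not isolated)
Conditions: H5IO6 (2 equiv), EtOAc, 23 °C
Reagents that add atoms: none
Why: Periodic acid hydrolyses the terminal acetonide and then cleaves the 1,2‑diol (Malaprade cleavage), giving the C7 aldehyde in one operation without touching the C8 stereocenter.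

**Step 10**
Reactants: 16 (the C7 aldehyde above); 17 methyl acrylate
Product: 18 methyl (4S,7R,10E)‑10‑(acetoxymethyl)‑7‑[(TBS)oxy]‑12‑[(TBDPS)oxy]‑3‑hydroxy‑4‑(PMB‑oxy)‑2,6‑dimethylidenedodec‑10‑enoate (C3 epimers)
Conditions: DABCO (1 equiv), methyl acrylate (10 equiv), 1,4‑dioxane/H2O (1:1), 0 → 23 °C
Reagents that add atoms: none
Why: Morita–Baylis–Hillman reaction of the activated α‑alkoxy aldehyde, where the configuration of the new carbinol (C7) does not matter because that carbon becomes sp2 in step 13.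

**Step 11**
Reactants: 18 (the Baylis–Hillman adduct above)
Product: 19 methyl (4S,7R,10E)‑10‑(acetoxymethyl)‑7‑[(TBS)oxy]‑3,12‑dihydroxy‑4‑(PMB‑oxy)‑2,6‑dimethylidenedodec‑10‑enoate (C3 epimers)
Conditions: Bu4NF (1.2 equiv), AcOH (1.2 equiv), THF, 0 °C
Reagents that add atoms: none
Why: Buffered fluoride cleaves the primary TBDPS ether much faster than the hindered secondary TBS ether, and the acetic acid buffer protects the acetate and the acrylate.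

**Step 12**
Reactants: 19 (the C6 alcohol above)
Product: 20 methyl (4S,7R,10E)‑10‑(acetoxymethyl)‑7‑[(TBS)oxy]‑3‑hydroxy‑4‑(PMB‑oxy)‑2,6‑dimethylidene‑12‑oxododec‑10‑enoate (C3 epimers)
Conditions: MnO2 (20 equiv), CH2Cl2, 23 °C
Reagents that add atoms: none
Why: MnO2 oxidises only the electron‑rich primary allylic alcohol (the electron‑poor secondary Baylis–Hillman alcohol is inert) and does not isomerise the enal, so C6 stays cis to C3.

**Step 13**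
Reactants: 20 (the enal above)
Product: 21 methyl (2Z,4S,7R,10E)‑10‑(acetoxymethyl)‑2‑(bromomethyl)‑7‑[(TBS)oxy]‑4‑(PMB‑oxy)‑6‑methylidene‑12‑oxododeca‑2,10‑dienoate
Conditions: N‑bromosuccinimide, Me2S, CH2Cl2, 0 → 23 °C
Reagents that add atoms: N‑bromosuccinimide, O=C1CCC(=O)N1Br
Why: Corey–Kim‑type activation of the Baylis–Hillman alcohol followed by SN2′ attack of bromide gives the thermodynamically preferred (2Z)‑2‑(bromomethyl)enoate, and the enal and ethers are inert.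

**Step 14 (key step)**
Reactants: 21 (the bromo‑enal above)
Product: 23 [(3aR,4S,7R,10E,11aS)‑7‑[(TBS)oxy]‑4‑(PMB‑oxy)‑3,6‑dimethylidene‑2‑oxo‑2,3,3a,4,5,6,7,8,9,11a‑decahydrocyclodeca[b]furan‑10‑yl]methyl acetate, via cyclodecenyl hydroxy ester 22 (not isolated)
Conditions: CrCl2 (8 equiv), DMF, 23 °C, syringe‑pump addition of 21 (final 3 mM); aq NH4Cl
Reagents that add atoms: none
Why: Intramolecular Nozaki–Hiyama‑type (Barbier) 2‑(alkoxycarbonyl)allylation, in which divalent chromium turns the allylic bromide into an allylchromium that adds through C7 to the enal in a chair transition state with the C8 chain cis to CH2Cr (syn adduct, hence the cis ring fusion and 6S) and with the aldehyde, tethered through C9, approaching the C7 face anti to the C8–OPMB bond in the A(1,3)‑minimised rotamer (7R), after which the chromium alkoxide closes the γ‑lactone on the methyl ester so that the ten‑membered carbocycle and the lactone form in the same operation.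

**Step 15**
Reactants: 23 (the PMB‑protected lactone above)
Product: 24 [(3aR,4S,7R,10E,11aS)‑7‑[(TBS)oxy]‑4‑hydroxy‑3,6‑dimethylidene‑2‑oxo‑2,3,3a,4,5,6,7,8,9,11a‑decahydrocyclodeca[b]furan‑10‑yl]methyl acetate
Conditions: DDQ (1.5 equiv), CH2Cl2/pH 7 buffer (10:1), 0 → 23 °C
Reagents that add atoms: none
Why: Oxidative PMB cleavage by hydride abstraction frees the C8 hydroxyl while the silyl ether, acetate, exo‑methylene lactone and alkenes are untouched.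

**Step 16**
Reactants: 25 dimethyl (R)‑malate
Product: 26 methyl (3R)‑3,4‑dihydroxybutanoate
Conditions: BH3·SMe2 (1.05 equiv), NaBH4 (5 mol%), THF, 0 → 23 °C; MeOH, then aqueous work‑up
Reagents that add atoms: none
Why: Hydroxyl‑directed borane reduction through a five‑membered alkoxyborane reduces only the ester next to the hydroxyl, and the stereocenter is not involved.

**Step 17**
Reactants: 26 methyl (3R)‑3,4‑dihydroxybutanoate
Product: 27 methyl (3R)‑3,4‑bis[(TBS)oxy]butanoate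
Conditions: TBSCl (2.5 equiv), imidazole, DMF, 23 °C
Reagents that add atoms: tert‑butyldimethylsilyl chloride, CC(C)(C)[Si](C)(C)Cl
Why: Bis‑silylation prevents lactonization of the diol ester and gives groups that leave together with the C1 silyl ether in the last step.

**Step 18**
Reactants: 27 methyl (3R)‑3,4‑bis[(TBS)oxy]butanoate
Product: 30 methyl (3R)‑3,4‑bis[(TBS)oxy]‑2‑methylidenebutanoate, via Mannich base 28 (not isolated), via ammonium iodide 29 (not isolated)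
Conditions: LiN(i‑Pr)2, THF, −78 °C; Me2N=CH2 iodide, −78 → 0 °C; then MeI, MeOH, 23 °C; then K2CO3, CH2Cl2/H2O
Reagents that add atoms: Eschenmoser's salt, C=[N+](C)C.[I-]
Why: Ester‑enolate Mannich reaction at −78 °C (cold enough to suppress β‑elimination of the silyloxy group), then exhaustive methylation and E1cB loss of trimethylamine give the α‑methylene ester without touching the C3 stereocenter.

**Step 19**
Reactants: 30 methyl (3R)‑3,4‑bis[(TBS)oxy]‑2‑methylidenebutanoate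
Product: 31 (3R)‑3,4‑bis[(TBS)oxy]‑2‑methylidenebutanoic acid
Conditions: LiOH·H2O, THF/H2O, 0 → 23 °C; then 1 M HCl to pH 3
Reagents that add atoms: lithium hydroxide, [Li+].[OH-]
Why: Saponification of the methyl ester, to which the TBS ethers are stable at room temperature.

**Step 20**
Reactants: 24 (the 8‑hydroxy lactone above); 31 (3R)‑3,4‑bis[(TBS)oxy]‑2‑methylidenebutanoic acid
Product: 33 (3aR,4S,7R,10E,11aS)‑10‑(acetoxymethyl)‑7‑[(TBS)oxy]‑3,6‑dimethylidene‑2‑oxo‑2,3,3a,4,5,6,7,8,9,11a‑decahydrocyclodeca[b]furan‑4‑yl (3R)‑3,4‑bis[(TBS)oxy]‑2‑methylidenebutanoate, via mixed anhydride 32 (not isolated)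
Conditions: 2,4,6‑Cl3C6H2COCl, Et3N, THF, 23 °C; then 24, DMAP, toluene, 23 °C
Reagents that add atoms: none
Why: Yamaguchi esterification, in which the mixed anhydride acylates the hindered secondary C8 alcohol under DMAP catalysis without touching any stereocenter.

**Step 21**
Reactants: 33 (the tris‑silyl ester above)
Product: 34 (3aR,4S,7R,10E,11aS)‑10‑(acetoxymethyl)‑7‑hydroxy‑3,6‑dimethylidene‑2‑oxo‑2,3,3a,4,5,6,7,8,9,11a‑decahydrocyclodeca[b]furan‑4‑yl (3R)‑3,4‑dihydroxy‑2‑methylidenebutanoate (CNP0245550.1)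
Conditions: HF·pyridine, pyridine, THF, 0 → 23 °C
Reagents that add atoms: none
Why: Buffered HF·pyridine removes the three TBS ethers while the acetate, both unsaturated esters and the lactone are stable to these mildly acidic conditions.

**Compound list**
1 | 2‑butyne‑1,4‑diol | OCC#CCO | starting material
2 | 2‑(2‑bromoethyl)‑1,3‑dioxolane | BrCCC1OCCO1 | starting material
3 | [2‑(1,3‑dioxolan‑2‑yl)ethyl]magnesium bromide (not isolated) | Br[Mg]CCC1OCCO1 | intermediate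
4 | vinylmagnesium bromide bis(bromomagnesium alkoxide) of 5, Mg on C5 cis to C15H2O (not isolated) | Br[Mg]OC/C(CCC1OCCO1)=C(/CO[Mg]Br)[Mg]Br | intermediate
5 | (2E)‑2‑[2‑(1,3‑dioxolan‑2‑yl)ethyl]but‑2‑ene‑1,4‑diol | OC/C(CCC1OCCO1)=C/CO | intermediate
6 | (2E)‑4‑[(TBDPS)oxy]‑2‑[2‑(1,3‑dioxolan‑2‑yl)ethyl]but‑2‑en‑1‑ol | OC/C(CCC1OCCO1)=C/CO[Si](c1ccccc1)(c1ccccc1)C(C)(C)C | intermediate
7 | (2E)‑4‑[(TBDPS)oxy]‑2‑[2‑(1,3‑dioxolan‑2‑yl)ethyl]but‑2‑en‑1‑yl acetate | CC(=O)OC/C(CCC1OCCO1)=C/CO[Si](c1ccccc1)(c1ccccc1)C(C)(C)C | intermediate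
8 | (2E)‑4‑[(TBDPS)oxy]‑2‑(3‑oxopropyl)but‑2‑en‑1‑yl acetate | CC(=O)OC/C(CCC=O)=C/CO[Si](c1ccccc1)(c1ccccc1)C(C)(C)C | intermediate
9 | (R)‑2,2‑dimethyl‑1,3‑dioxolane‑4‑carbaldehyde | O=C[C@H]1COC(C)(C)O1 | starting material
10 | 2,3‑dibromopropene | BrCC(Br)=C | starting material
11 | (1S)‑3‑bromo‑1‑[(4R)‑2,2‑dimethyl‑1,3‑dioxolan‑4‑yl]but‑3‑en‑1‑ol | C=C(Br)C[C@H](O)[C@H]1COC(C)(C)O1 | intermediate
12 | (4R)‑4‑[(1S)‑3‑bromo‑1‑(PMB‑oxy)but‑3‑en‑1‑yl]‑2,2‑dimethyl‑1,3‑dioxolane | C=C(Br)C[C@H](OCc1ccc(OC)cc1)[C@H]1COC(C)(C)O1 | intermediate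
13 | (2E)‑4‑[(TBDPS)oxy]‑2‑{(3R,6S)‑6‑[(4R)‑2,2‑dimethyl‑1,3‑dioxolan‑4‑yl]‑3‑hydroxy‑6‑(PMB‑oxy)‑4‑methylidenehexyl}but‑2‑en‑1‑yl acetate | CC(=O)OC/C(CC[C@@H](O)C(=C)C[C@H](OCc1ccc(OC)cc1)[C@H]1COC(C)(C)O1)=C/CO[Si](c1ccccc1)(c1ccccc1)C(C)(C)C | intermediate
14 | (2E)‑4‑[(TBDPS)oxy]‑2‑{(3R,6S)‑3‑[(TBS)oxy]‑6‑[(4R)‑2,2‑dimethyl‑1,3‑dioxolan‑4‑yl]‑6‑(PMB‑oxy)‑4‑methylidenehexyl}but‑2‑en‑1‑yl acetate | CC(=O)OC/C(CC[C@@H](O[Si](C)(C)C(C)(C)C)C(=C)C[C@H](OCc1ccc(OC)cc1)[C@H]1COC(C)(C)O1)=C/CO[Si](c1ccccc1)(c1ccccc1)C(C)(C)C | intermediate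
15 | (2E)‑4‑[(TBDPS)oxy]‑2‑{(3R,6S,7R)‑3‑[(TBS)oxy]‑7,8‑dihydroxy‑6‑(PMB‑oxy)‑4‑methylideneoctyl}but‑2‑en‑1‑yl acetate (not isolated) | CC(=O)OC/C(CC[C@@H](O[Si](C)(C)C(C)(C)C)C(=C)C[C@H](OCc1ccc(OC)cc1)[C@H](O)CO)=C/CO[Si](c1ccccc1)(c1ccccc1)C(C)(C)C | intermediate
16 | (2E)‑4‑[(TBDPS)oxy]‑2‑{(3R,6S)‑3‑[(TBS)oxy]‑6‑(PMB‑oxy)‑4‑methylidene‑7‑oxoheptyl}but‑2‑en‑1‑yl acetate | CC(=O)OC/C(CC[C@@H](O[Si](C)(C)C(C)(C)C)C(=C)C[C@H](OCc1ccc(OC)cc1)C=O)=C/CO[Si](c1ccccc1)(c1ccccc1)C(C)(C)C | intermediate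
17 | methyl acrylate | C=CC(=O)OC | starting material
18 | methyl (4S,7R,10E)‑10‑(acetoxymethyl)‑7‑[(TBS)oxy]‑12‑[(TBDPS)oxy]‑3‑hydroxy‑4‑(PMB‑oxy)‑2,6‑dimethylidenedodec‑10‑enoate (C3 epimers) | CC(=O)OC/C(CC[C@@H](O[Si](C)(C)C(C)(C)C)C(=C)C[C@H](OCc1ccc(OC)cc1)C(O)C(=C)C(=O)OC)=C/CO[Si](c1ccccc1)(c1ccccc1)C(C)(C)C | intermediate
19 | methyl (4S,7R,10E)‑10‑(acetoxymethyl)‑7‑[(TBS)oxy]‑3,12‑dihydroxy‑4‑(PMB‑oxy)‑2,6‑dimethylidenedodec‑10‑enoate (C3 epimers) | CC(=O)OC/C(CC[C@@H](O[Si](C)(C)C(C)(C)C)C(=C)C[C@H](OCc1ccc(OC)cc1)C(O)C(=C)C(=O)OC)=C/CO | intermediate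
20 | methyl (4S,7R,10E)‑10‑(acetoxymethyl)‑7‑[(TBS)oxy]‑3‑hydroxy‑4‑(PMB‑oxy)‑2,6‑dimethylidene‑12‑oxododec‑10‑enoate (C3 epimers) | CC(=O)OC/C(CC[C@@H](O[Si](C)(C)C(C)(C)C)C(=C)C[C@H](OCc1ccc(OC)cc1)C(O)C(=C)C(=O)OC)=C/C=O | intermediate
21 | methyl (2Z,4S,7R,10E)‑10‑(acetoxymethyl)‑2‑(bromomethyl)‑7‑[(TBS)oxy]‑4‑(PMB‑oxy)‑6‑methylidene‑12‑oxododeca‑2,10‑dienoate | CC(=O)OC/C(CC[C@@H](O[Si](C)(C)C(C)(C)C)C(=C)C[C@H](OCc1ccc(OC)cc1)/C=C(\CBr)C(=O)OC)=C/C=O | intermediate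
22 | methyl 2‑[(1S,2S,3E,7R,10S)‑4‑(acetoxymethyl)‑7‑[(TBS)oxy]‑2‑hydroxy‑10‑(PMB‑oxy)‑8‑methylidenecyclodec‑3‑en‑1‑yl]prop‑2‑enoate, formed as its chromium alkoxide (not isolated) | O[C@H]1/C=C(/COC(C)=O)CC[C@@H](O[Si](C)(C)C(C)(C)C)C(=C)C[C@H](OCc2ccc(OC)cc2)[C@H]1C(=C)C(=O)OC | intermediate
23 | [(3aR,4S,7R,10E,11aS)‑7‑[(TBS)oxy]‑4‑(PMB‑oxy)‑3,6‑dimethylidene‑2‑oxo‑2,3,3a,4,5,6,7,8,9,11a‑decahydrocyclodeca[b]furan‑10‑yl]methyl acetate | C=C1C(=O)O[C@H]2/C=C(/COC(C)=O)CC[C@@H](O[Si](C)(C)C(C)(C)C)C(=C)C[C@H](OCc3ccc(OC)cc3)[C@@H]12 | intermediate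
24 | [(3aR,4S,7R,10E,11aS)‑7‑[(TBS)oxy]‑4‑hydroxy‑3,6‑dimethylidene‑2‑oxo‑2,3,3a,4,5,6,7,8,9,11a‑decahydrocyclodeca[b]furan‑10‑yl]methyl acetate | C=C1C(=O)O[C@H]2/C=C(/COC(C)=O)CC[C@@H](O[Si](C)(C)C(C)(C)C)C(=C)C[C@H](O)[C@@H]12 | intermediate
25 | dimethyl (R)‑malate | COC(=O)C[C@@H](O)C(=O)OC | starting material
26 | methyl (3R)‑3,4‑dihydroxybutanoate | COC(=O)C[C@@H](O)CO | intermediate
27 | methyl (3R)‑3,4‑bis[(TBS)oxy]butanoate | COC(=O)C[C@@H](O[Si](C)(C)C(C)(C)C)CO[Si](C)(C)C(C)(C)C | intermediate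
28 | methyl (3R)‑3,4‑bis[(TBS)oxy]‑2‑[(dimethylamino)methyl]butanoate, C2 epimers (not isolated) | COC(=O)C(CN(C)C)[C@@H](O[Si](C)(C)C(C)(C)C)CO[Si](C)(C)C(C)(C)C | intermediate
29 | [(3R)‑3,4‑bis[(TBS)oxy]‑2‑(methoxycarbonyl)butyl]trimethylammonium iodide (not isolated) | COC(=O)C(C[N+](C)(C)C)[C@@H](O[Si](C)(C)C(C)(C)C)CO[Si](C)(C)C(C)(C)C.[I-] | intermediate
30 | methyl (3R)‑3,4‑bis[(TBS)oxy]‑2‑methylidenebutanoate | COC(=O)C(=C)[C@@H](O[Si](C)(C)C(C)(C)C)CO[Si](C)(C)C(C)(C)C | intermediate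
31 | (3R)‑3,4‑bis[(TBS)oxy]‑2‑methylidenebutanoic acid | OC(=O)C(=C)[C@@H](O[Si](C)(C)C(C)(C)C)CO[Si](C)(C)C(C)(C)C | intermediate
32 | (3R)‑3,4‑bis[(TBS)oxy]‑2‑methylidenebutanoic 2,4,6‑trichlorobenzoic anhydride (not isolated) | O=C(OC(=O)C(=C)[C@@H](O[Si](C)(C)C(C)(C)C)CO[Si](C)(C)C(C)(C)C)c1c(Cl)cc(Cl)cc1Cl | intermediate
33 | (3aR,4S,7R,10E,11aS)‑10‑(acetoxymethyl)‑7‑[(TBS)oxy]‑3,6‑dimethylidene‑2‑oxo‑2,3,3a,4,5,6,7,8,9,11a‑decahydrocyclodeca[b]furan‑4‑yl (3R)‑3,4‑bis[(TBS)oxy]‑2‑methylidenebutanoate | C=C1C(=O)O[C@H]2/C=C(/COC(C)=O)CC[C@@H](O[Si](C)(C)C(C)(C)C)C(=C)C[C@H](OC(=O)C(=C)[C@@H](O[Si](C)(C)C(C)(C)C)CO[Si](C)(C)C(C)(C)C)[C@@H]12 | intermediate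
34 | (3aR,4S,7R,10E,11aS)‑10‑(acetoxymethyl)‑7‑hydroxy‑3,6‑dimethylidene‑2‑oxo‑2,3,3a,4,5,6,7,8,9,11a‑decahydrocyclodeca[b]furan‑4‑yl (3R)‑3,4‑dihydroxy‑2‑methylidenebutanoate | C=C1C(=O)O[C@H]2/C=C(/COC(C)=O)CC[C@@H](O)C(=C)C[C@H](OC(=O)C(=C)[C@@H](O)CO)[C@@H]12 | target

**Totals**
Total step count: 21. Longest linear sequence: 15 (steps 1–4, 7–15, 20, 21).

**Three steps most likely to fail, with fallbacks**

Step 14 (ring closure). Risks are oligomerization, attack through the CH2 terminus (twelve‑membered ring), loss of the C8 ether from the allylchromium, and the wrong C6/C7 diastereomer. The fallback replaces the stoichiometric reduction of an allylic bromide by a catalytic umpolung of an allylic ester. It sets out from 20: acetylation of the Baylis–Hillman hydroxyl (Ac2O, DMAP, pyridine, CH2Cl2) gives methyl (4S,7R,10E)‑3‑acetoxy‑10‑(acetoxymethyl)‑7‑[(TBS)oxy]‑4‑(PMB‑oxy)‑2,6‑dimethylidene‑12‑oxododec‑10‑enoate F1. With Pd(PPh3)4 (zerovalent palladium, 10 mol%) and Et2Zn (3 equiv) in THF at high dilution, the π‑allylpalladium complex is transmetalated to an allylzinc that adds to the enal within the molecule; the zinc alkoxide lactonizes via 22, and the route is rejoined at 23.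

Step 7 (fragment coupling that sets C1). Risks are the slow oxidative addition of a 2‑bromoalkene, ionization of the allylic acetate by zerovalent nickel, and an uncertain sense or level of induction. The fallback sets C1 by ketone reduction instead of aldehyde addition. It sets out from 8 and 12: a ligand‑free CrCl2/NiCl2 coupling in DMF gives (2E)‑4‑[(TBDPS)oxy]‑2‑{(3RS,6S)‑6‑[(4R)‑2,2‑dimethyl‑1,3‑dioxolan‑4‑yl]‑3‑hydroxy‑6‑(PMB‑oxy)‑4‑methylidenehexyl}but‑2‑en‑1‑yl acetate F2 as a C1 epimer mixture. Dess–Martin periodinane oxidation gives (2E)‑4‑[(TBDPS)oxy]‑2‑{(6S)‑6‑[(4R)‑2,2‑dimethyl‑1,3‑dioxolan‑4‑yl]‑6‑(PMB‑oxy)‑4‑methylidene‑3‑oxohexyl}but‑2‑en‑1‑yl acetate F3. Reduction with (S)‑2‑methyl‑CBS‑oxazaborolidine and catecholborane at −78 °C, with the α‑substituted vinyl group as the large substituent, gives the (1R)‑alcohol, and the route is rejoined at 13.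

Step 10 (Baylis–Hillman reaction). Risks are a slow reaction and amine‑induced epimerization of the α‑alkoxy aldehyde at C8. The fallback is an aldol and selenoxide‑elimination sequence. It sets out from 16: the lithium enolate of methyl 3‑(phenylselanyl)propanoate (LiN(i‑Pr)2, THF, −78 °C) adds to the aldehyde to give methyl (4S,7R,10E)‑10‑(acetoxymethyl)‑7‑[(TBS)oxy]‑12‑[(TBDPS)oxy]‑3‑hydroxy‑4‑(PMB‑oxy)‑6‑methylidene‑2‑[(phenylselanyl)methyl]dodec‑10‑enoate F4. Oxidation with H2O2 and pyridine at 0 °C, followed by syn‑elimination of the selenoxide, gives the α‑methylene ester, and the route is rejoined at 18.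

**Further compounds**
F1 | step 14 | methyl (4S,7R,10E)‑3‑acetoxy‑10‑(acetoxymethyl)‑7‑[(TBS)oxy]‑4‑(PMB‑oxy)‑2,6‑dimethylidene‑12‑oxododec‑10‑enoate (C3 epimers) | CC(=O)OC/C(CC[C@@H](O[Si](C)(C)C(C)(C)C)C(=C)C[C@H](OCc1ccc(OC)cc1)C(OC(C)=O)C(=C)C(=O)OC)=C/C=O
F2 | step 7 | (2E)‑4‑[(TBDPS)oxy]‑2‑{(3RS,6S)‑6‑[(4R)‑2,2‑dimethyl‑1,3‑dioxolan‑4‑yl]‑3‑hydroxy‑6‑(PMB‑oxy)‑4‑methylidenehexyl}but‑2‑en‑1‑yl acetate | CC(=O)OC/C(CCC(O)C(=C)C[C@H](OCc1ccc(OC)cc1)[C@H]1COC(C)(C)O1)=C/CO[Si](c1ccccc1)(c1ccccc1)C(C)(C)C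
F3 | step 7 | (2E)‑4‑[(TBDPS)oxy]‑2‑{(6S)‑6‑[(4R)‑2,2‑dimethyl‑1,3‑dioxolan‑4‑yl]‑6‑(PMB‑oxy)‑4‑methylidene‑3‑oxohexyl}but‑2‑en‑1‑yl acetate | CC(=O)OC/C(CCC(=O)C(=C)C[C@H](OCc1ccc(OC)cc1)[C@H]1COC(C)(C)O1)=C/CO[Si](c1ccccc1)(c1ccccc1)C(C)(C)C
F4 | step 10 | methyl (4S,7R,10E)‑10‑(acetoxymethyl)‑7‑[(TBS)oxy]‑12‑[(TBDPS)oxy]‑3‑hydroxy‑4‑(PMB‑oxy)‑6‑methylidene‑2‑[(phenylselanyl)methyl]dodec‑10‑enoate | CC(=O)OC/C(CC[C@@H](O[Si](C)(C)C(C)(C)C)C(=C)C[C@H](OCc1ccc(OC)cc1)C(O)C(C[Se]c1ccccc1)C(=O)OC)=C/CO[Si](c1ccccc1)(c1ccccc1)C(C)(C)C
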